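The oxocane is hidden in an oxolane. The ring oxygen, C12, C11, C10 and C9 can close to a five-membered ring. C9 bears oxygen in the target, so the ether oxygen enters as the C9 carbinol oxygen and later moves from C9 to C6. The key step is a Prins–pinacol union of an acyclic vinyl diol (C1–C11 plus one sacrificial carbinol carbon, C9a) with (S)-2-silyloxybutanal (C12–C15). In one operation it forms O–C12, C11–C12 and C9–C10 and sets C10 and C12. Baeyer–Villiger excision of C9a and an oxonium ring expansion then deliver the eight-membered ring.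

Key step: step 9

Remark: acetogenin numbering (C1 = terminal alkyne carbon, C15 = methyl) is used for every intermediate, and the extra carbinol carbon that is later excised is called C9a.

Step 1
Reactants: 1 methyl (S)-2-hydroxybutanoate
Product: 2 methyl (S)-2-(tert-butyldimethylsilyloxy)butanoate
Conditions: TBSCl, imidazole, DMF, 23 °C
Reagents that add atoms: tert-butyldimethylsilyl chloride, CC(C)(C)[Si](C)(C)Cl
Why: Standard O-silylation masks the future C13 oxygen as a group that cannot act as a neighbouring nucleophile later, and the stereocentre is not touched.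

Step 2
Reactants: 2 methyl (S)-2-(tert-butyldimethylsilyloxy)butanoate
Product: 3 (S)-2-(tert-butyldimethylsilyloxy)butanal (C12–C15)
Conditions: iBu2AlH, CH2Cl2, −78 °C; aq Rochelle salt
Reagents that add atoms: none
Why: Partial ester reduction should stop at the aldehyde because the aluminium hemiacetal is stable at −78 °C, and the cold neutral work-up avoids epimerisation at C13.

Step 3
Reactants: 4 (±)-hexa-1,5-dien-3-ol
Product: 5 (1R)-1-[(2S)-oxiran-2-yl]but-3-en-1-ol (6S,7R)
Conditions: Ti(OiPr)4 (10 mol %), D-(−)-diisopropyl tartrate (12 mol %), tBuOOH (0.45 equiv), 4 Å MS, CH2Cl2, −20 °C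
Reagents that add atoms: tert-butyl hydroperoxide, CC(C)(C)OO
Why: This is a Sharpless asymmetric epoxidation run as a kinetic resolution, in which the D-(−)-tartrate catalyst should epoxidise only the allylic vinyl group of the fast (R)-alcohol to the erythro epoxy alcohol, setting C6 and C7 while the homoallylic alkene and the slow (S)-alcohol stay untouched.

Step 4
Reactants: 5 (1R)-1-[(2S)-oxiran-2-yl]but-3-en-1-ol
Product: 6 tert-butyldiphenylsilyl ether of 5 (6S,7R)
Conditions: TBDPSCl, imidazole, DMF, 23 °C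
Reagents that add atoms: tert-butyldiphenylsilyl chloride, CC(C)(C)[Si](Cl)(c1ccccc1)c1ccccc1
Why: O-silylation with the acid-robust TBDPS group keeps the C7 oxygen masked until the last step, so that it alone ends as the free hydroxyl.

Step 5
Reactants: 6 tert-butyldiphenylsilyl ether of 5
Product: 7 (4R,5S)-4-(tert-butyldiphenylsilyloxy)-10-(trimethylsilyl)dec-1-ene-7,9-diyn-5-ol (6S,7R)
Conditions: Me3SiC≡CC≡CSiMe3, MeLi·LiBr, THF, 0 °C; then 6, BF3·OEt2, −78 °C
Reagents that add atoms: 1,4-bis(trimethylsilyl)buta-1,3-diyne, C[Si](C)(C)C#CC#C[Si](C)(C)C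
Why: In this Yamaguchi–Hirao alkynylation the lithium diynide should open the BF3-activated terminal epoxide at the unsubstituted C5, which brings in C1–C4 and leaves the C6 configuration untouched.

Step 6
Reactants: 7 (4R,5S)-4-(tert-butyldiphenylsilyloxy)-10-(trimethylsilyl)dec-1-ene-7,9-diyn-5-ol
Product: 8 C6 methanesulfonate of 7 (6S,7R)
Conditions: MsCl, Et3N, CH2Cl2, 0 °C
Reagents that add atoms: methanesulfonyl chloride, CS(=O)(=O)Cl
Why: Mesylation with retention turns the C6 oxygen into the leaving group that the ether oxygen will displace in step 11.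

Step 7
Reactants: 8 C6 methanesulfonate of 7
Product: 10 (3R,4S)-3-(tert-butyldiphenylsilyloxy)-4-(methanesulfonyloxy)-9-(trimethylsilyl)nona-6,8-diynal (6S,7R), via ozonide 9 (not isolated)
Conditions: O3, CH2Cl2, −78 °C (stopped at the first blue tint); then PPh3, −78 → 23 °C
Reagents that add atoms: ozone, [O-][O+]=O
Why: Ozonolysis should cleave the terminal alkene far faster than the silyl-capped diyne, and its carbonyl oxygen on C9 is the atom that ends as the ring oxygen of the target.

Step 8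
Reactants: 10 (3R,4S)-3-(tert-butyldiphenylsilyloxy)-4-(methanesulfonyloxy)-9-(trimethylsilyl)nona-6,8-diynal
Product: 12 (3R,4S,6R,7S)-6-(tert-butyldiphenylsilyloxy)-3,4-dihydroxy-12-(trimethylsilyl)dodec-1-ene-9,11-diyn-7-yl methanesulfonate (6S,7R,9S,9aR), via allylboration adduct 11 (not isolated)
Conditions: allenylboronic acid pinacol ester, (+)-Ipc2BH, Et2O, 0 °C; then 10, −78 °C; then 30% H2O2, aq NaHCO3, 0 °C
Reagents that add atoms: allenylboronic acid pinacol ester, C=C=CB1OC(C)(C)C(C)(C)O1; hydrogen peroxide, OO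
Why: In this Brown-type allylboration the (E)-γ-boryl allylborane made by allene hydroboration should add through a chair transition state to the Re face of the aldehyde under control of the isopinocampheyl groups, setting (9S) and the anti C9a centre, and buffered oxidation replaces boron by hydroxyl with retention.

Step 9
Reactants: 12 vinyl diol (6S,7R,9S,9aR); 3 (S)-2-(tert-butyldimethylsilyloxy)butanal
Product: 15 (2S,3R,5S)-2,3-trans-2,5-cis oxolane-3-carbaldehyde (6S,7R,9S,10R,12S,13S), via dioxolane acetal 13 (not isolated), via all-cis aldehyde 14 (not isolated)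
Conditions: BF3·OEt2 (30 mol %), CH2Cl2, −55 → −20 °C; then Et3N, 23 °C
Reagents that add atoms: none
Why: BF3 condenses 12 and 3 to dioxolane 13 and reopens it to the (E)-oxocarbenium ion on the C9 oxygen (O–C12 bond); the vinyl terminus C11 then attacks C12 in a 6-endo Prins closure through a chair with the C8 and C13 chains equatorial, and the C10 cation is quenched by a pinacol 1,2-shift of C9 from C9a to C10 (C9–C10 bond), which contracts the oxane to the oxolane and releases C9a as the formyl group. The closest known reaction type is the Prins cyclisation–pinacol rearrangement of allylic diol acetals to 3-acyl oxolanes, and the alternative 2-oxonia-Cope/aldol pathway leads to the same product. One ring is closed, the oxolane, by 6-endo-trig cyclisation followed by ring contraction. C9 keeps its configuration because it migrates with retention, C12 is set cis to C9 by the chair, C13 comes from 3, and C10, first formed all-cis (14), is equilibrated by Et3N to the 2,3-trans aldehyde 15. The step needs only the oxocarbenium ion on the homoallylic C9 oxygen to cyclise, which the substrate secures because the ion on the allylic C9a oxygen can merely return to 13, and the low temperature should spare the mesylate, silyl ethers and diyne.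

Step 10
Reactants: 15 2,3-trans oxolane-3-carbaldehyde
Product: 16 (2S,3R,5S)-oxolan-3-yl formate (6S,7R,9S,10R,12S,13S)
Conditions: mCPBA, CH2Cl2, 0 → 23 °C
Reagents that add atoms: 3-chloroperoxybenzoic acid, OOC(=O)c1cccc(Cl)c1
Why: Baeyer–Villiger oxidation of the α-branched aldehyde should move the secondary C10 from C9a to oxygen with retention, so the sacrificial carbon becomes a formate that places the C10 oxygen trans to the C8 chain.

Step 11
Reactants: 16 oxolan-3-yl formate
Product: 19 (6R,7R,9R,10R,12S,13S)-oxocane-9,10,13-triol 7-TBDPS ether bearing the C1-silylated diyne side chain, via bicyclic oxonium mesylate 17 (not isolated), via hydroxy formate 18 (not isolated)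
Conditions: 2,6-lutidine, (CF3)2CHOH–H2O (9:1), 50 °C; then MeOH, camphorsulfonic acid (excess over lutidine), 23 °C
Reagents that add atoms: none
Why: This is a ring expansion through a bicyclic oxonium ion, in which the oxolane oxygen should displace the C6 mesylate with inversion (five-membered neighbouring-ether participation) to give 17, whose C9–O bond alone has a neighbouring formate that can open it with inversion to a dioxolanylium ion, so that hydrolysis gives oxocane 18 with the (6R) and (9R) centres and acid methanolysis then removes the formate and the C13 silyl ether but not the bulkier C7 silyl ether.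

Step 12
Reactants: 19 oxocane-9,10,13-triol 7-TBDPS ether
Product: 20 9,10,13-triacetate of 19
Conditions: Ac2O, pyridine, DMAP (cat.), CH2Cl2, 23 °C
Reagents that add atoms: acetic anhydride, CC(=O)OC(C)=O
Why: Exhaustive acetylation esterifies the three free hydroxyls, while the C7 oxygen stays silylated and thus differentiated.

Step 13
Reactants: 20 9,10,13-triacetate
Product: 21 (3Z)-enyne triacetate (C1-SiMe3 and C7-OTBDPS retained)
Conditions: Zn dust activated by Cu(OAc)2 and AgNO3, MeOH–H2O (1:1), 40 °C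
Reagents that add atoms: none
Why: In this Boland reduction, syn delivery of two hydrogens to the alkyl-substituted C3–C4 triple bond of the conjugated diyne should give the (Z)-alkene, whereas the silyl-capped C1–C2 triple bond is shielded and the acetates are inert.

Step 14
Reactants: 21 (3Z)-enyne triacetate
Product: 22 target (6R,7R,9R,10R,12S,13S,3Z)
Conditions: Bu4NF, AcOH (1:1), THF, 0 → 23 °C
Reagents that add atoms: none
Why: Fluoride-mediated desilylation cleaves the O–Si bond at C7 and the C–Si bond at C1 in one operation, and the acetic acid buffer should suppress acetyl migration to the freed C7 hydroxyl.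

Compound list
1 | methyl (S)-2-hydroxybutanoate | CC[C@H](O)C(=O)OC | starting material
2 | methyl (S)-2-(tert-butyldimethylsilyloxy)butanoate | CC[C@H](O[Si](C)(C)C(C)(C)C)C(=O)OC | intermediate
3 | (S)-2-(tert-butyldimethylsilyloxy)butanal | CC[C@H](O[Si](C)(C)C(C)(C)C)C=O | intermediate
4 | (±)-hexa-1,5-dien-3-ol | C=CCC(O)C=C | starting material
5 | (1R)-1-[(2S)-oxiran-2-yl]but-3-en-1-ol | C=CC[C@@H](O)[C@@H]1CO1 | intermediate
6 | tert-butyl{(1R)-1-[(2S)-oxiran-2-yl]but-3-enyloxy}diphenylsilane | C=CC[C@@H](O[Si](c1ccccc1)(c1ccccc1)C(C)(C)C)[C@@H]1CO1 | intermediate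
7 | (4R,5S)-4-(tert-butyldiphenylsilyloxy)-10-(trimethylsilyl)dec-1-ene-7,9-diyn-5-ol | C=CC[C@@H](O[Si](c1ccccc1)(c1ccccc1)C(C)(C)C)[C@@H](O)CC#CC#C[Si](C)(C)C | intermediate
8 | (4R,5S)-4-(tert-butyldiphenylsilyloxy)-10-(trimethylsilyl)dec-1-ene-7,9-diyn-5-yl methanesulfonate | C=CC[C@@H](O[Si](c1ccccc1)(c1ccccc1)C(C)(C)C)[C@@H](OS(C)(=O)=O)CC#CC#C[Si](C)(C)C | intermediate
9 | 1,2,4-trioxolane (ozonide) of 8, epimers at the ring carbon | C1OC(C[C@@H](O[Si](c2ccccc2)(c2ccccc2)C(C)(C)C)[C@@H](OS(C)(=O)=O)CC#CC#C[Si](C)(C)C)OO1 | intermediate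
10 | (3R,4S)-3-(tert-butyldiphenylsilyloxy)-4-(methanesulfonyloxy)-9-(trimethylsilyl)nona-6,8-diynal | O=CC[C@@H](O[Si](c1ccccc1)(c1ccccc1)C(C)(C)C)[C@@H](OS(C)(=O)=O)CC#CC#C[Si](C)(C)C | intermediate
11 | allylboration adduct: C9 bis(isopinocampheyl)borinate, C9a pinacol boronate | C=C[C@@H](B1OC(C)(C)C(C)(C)O1)[C@@H](OB([C@H]2C[C@H]3C[C@@H]([C@@H]2C)C3(C)C)[C@H]2C[C@H]3C[C@@H]([C@@H]2C)C3(C)C)C[C@@H](O[Si](c2ccccc2)(c2ccccc2)C(C)(C)C)[C@@H](OS(C)(=O)=O)CC#CC#C[Si](C)(C)C | intermediate
12 | (3R,4S,6R,7S)-6-(tert-butyldiphenylsilyloxy)-3,4-dihydroxy-12-(trimethylsilyl)dodec-1-ene-9,11-diyn-7-yl methanesulfonate | C=C[C@@H](O)[C@@H](O)C[C@@H](O[Si](c1ccccc1)(c1ccccc1)C(C)(C)C)[C@@H](OS(C)(=O)=O)CC#CC#C[Si](C)(C)C | intermediate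
13 | 1,3-dioxolane acetal of 12 and 3, epimers at the acetal carbon C12 | C=C[C@H]1OC([C@H](CC)O[Si](C)(C)C(C)(C)C)O[C@H]1C[C@@H](O[Si](c2ccccc2)(c2ccccc2)C(C)(C)C)[C@@H](OS(C)(=O)=O)CC#CC#C[Si](C)(C)C | intermediate
14 | (2S,3S,5S)-all-cis oxolane-3-carbaldehyde: C2 bears the (2R,3S)-2-(TBDPSO)-3-(mesyloxy)-8-(trimethylsilyl)octa-5,7-diynyl chain, C5 the (1S)-1-(TBSO)propyl group | CC[C@H](O[Si](C)(C)C(C)(C)C)[C@@H]1C[C@H](C=O)[C@@H](O1)C[C@@H](O[Si](c2ccccc2)(c2ccccc2)C(C)(C)C)[C@@H](OS(C)(=O)=O)CC#CC#C[Si](C)(C)C | intermediate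
15 | (2S,3R,5S)-epimer of 14 (formyl trans to both side chains) | CC[C@H](O[Si](C)(C)C(C)(C)C)[C@@H]1C[C@@H](C=O)[C@@H](O1)C[C@@H](O[Si](c2ccccc2)(c2ccccc2)C(C)(C)C)[C@@H](OS(C)(=O)=O)CC#CC#C[Si](C)(C)C | intermediate
16 | (2S,3R,5S)-oxolan-3-yl formate with the side chains of 15 | CC[C@H](O[Si](C)(C)C(C)(C)C)[C@@H]1C[C@@H](OC=O)[C@@H](O1)C[C@@H](O[Si](c2ccccc2)(c2ccccc2)C(C)(C)C)[C@@H](OS(C)(=O)=O)CC#CC#C[Si](C)(C)C | intermediate
17 | cis-fused 1-oxoniabicyclo[3.3.0]octane mesylate (oxygen bonded to C6, C9, C12) | CC[C@H](O[Si](C)(C)C(C)(C)C)[C@@H]1C[C@@H](OC=O)[C@@H]2C[C@@H](O[Si](c3ccccc3)(c3ccccc3)C(C)(C)C)[C@@H](CC#CC#C[Si](C)(C)C)[O+]12.CS(=O)(=O)[O-] | intermediate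
18 | oxocane 9-ol 10-formate (drawn isomer; the 9-formate 10-ol converges), 7-OTBDPS, 13-OTBS | C[Si](C)(C)C#CC#CC[C@H]1O[C@H]([C@H](CC)O[Si](C)(C)C(C)(C)C)C[C@@H](OC=O)[C@H](O)C[C@H]1O[Si](c2ccccc2)(c2ccccc2)C(C)(C)C | intermediate
19 | (6R,7R,9R,10R,12S,13S)-oxocane-9,10,13-triol, 7-OTBDPS, C1-SiMe3 diyne | C[Si](C)(C)C#CC#CC[C@H]1O[C@H]([C@H](CC)O)C[C@@H](O)[C@H](O)C[C@H]1O[Si](c2ccccc2)(c2ccccc2)C(C)(C)C | intermediate
20 | 9,10,13-triacetate of 19 | C[Si](C)(C)C#CC#CC[C@H]1O[C@H]([C@H](CC)OC(C)=O)C[C@@H](OC(C)=O)[C@H](OC(C)=O)C[C@H]1O[Si](c2ccccc2)(c2ccccc2)C(C)(C)C | intermediate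
21 | (3Z)-enyne triacetate, 7-OTBDPS, C1-SiMe3 | C[Si](C)(C)C#C/C=C\C[C@H]1O[C@H]([C@H](CC)OC(C)=O)C[C@@H](OC(C)=O)[C@H](OC(C)=O)C[C@H]1O[Si](c2ccccc2)(c2ccccc2)C(C)(C)C | intermediate
22 | CNP0352372.1, (3Z,6R,7R,9R,10R,12S,13S)-9,10,13-triacetoxy-6,12-epoxypentadec-3-en-1-yn-7-ol | C#C/C=C\C[C@H]1O[C@H]([C@H](CC)OC(C)=O)C[C@@H](OC(C)=O)[C@H](OC(C)=O)C[C@H]1O | target

Total steps: 14. Longest linear sequence: 12 steps (steps 3–14, from 4).

Steps most likely to fail

Step 11.
- What may go wrong: the deactivated ether oxygen may ionise the mesylate too slowly. Elimination toward the conjugated enediyne could then compete, or the oxonium ion could be opened at C6 or C12 instead of C9.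
- Fallback: it sets out from 16 and returns at 19, and it changes the group that ends the cascade to one that is consumed irreversibly.
- Ammonia in methanol (0 °C) frees the C10 alcohol F6, and Boc2O/DMAP gives the tert-butyl carbonate F7.
- The same solvolysis should now end by loss of 2-methylpropene to give the neutral trans-fused cyclic carbonate F8.
- iBu2AlH (−78 °C) frees the 9,10-diol F9, and acid methanolysis of the C13 silyl ether gives 19.

Step 9.
- What may go wrong: the union may stall at the acetal, stereochemical fidelity may erode through a reversible 2-oxonia-Cope process, or the acid may strip silyl ethers before the slow attack of the unsubstituted vinyl group.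
- Fallback: it sets out from 12 and returns at 15, and it changes how the oxocarbenium ion is made.
- Me3SiCl/imidazole gives the bis(trimethylsilyl) ether F1.
- F1 is joined with 3 under Me3SiOTf (10 mol %, CH2Cl2, −78 °C).
- The ion then forms by silyl-modified condensation without free acetal or water, the C9a silyl ether ends the pinacol shift, and both bonds still form in one operation.
- Et3N equilibration of 14 then gives 15.

Step 10.
- What may go wrong: hydride rather than carbon may migrate in the Criegee adduct, because C10 is made electron-poor by its β-oxygens, and this would over-oxidise the aldehyde to the carboxylic acid.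
- Fallback: it sets out from 15 and returns at 20.
- MeMgBr (−78 °C) gives the secondary alcohol F2, and Dess–Martin periodinane gives the methyl ketone F3.
- CF3CO3H/Na2HPO4 should move the secondary carbon in preference to methyl and give the C10 acetate F4.
- The conditions of step 11 use this acetate as the neighbouring group and give the oxocane 9,13-diol 10-acetate F5.
- Acetylation as in step 12 gives 20.

Further compounds
F1 | step 9 | bis(trimethylsilyl) ether of 12 | C=C[C@@H](O[Si](C)(C)C)[C@@H](O[Si](C)(C)C)C[C@@H](O[Si](c1ccccc1)(c1ccccc1)C(C)(C)C)[C@@H](OS(C)(=O)=O)CC#CC#C[Si](C)(C)C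
F2 | step 10 | C10 (1-hydroxyethyl) oxolane, epimers at the new carbinol | CC[C@H](O[Si](C)(C)C(C)(C)C)[C@@H]1C[C@@H](C(C)O)[C@@H](O1)C[C@@H](O[Si](c2ccccc2)(c2ccccc2)C(C)(C)C)[C@@H](OS(C)(=O)=O)CC#CC#C[Si](C)(C)C
F3 | step 10 | C10 acetyl oxolane (2S,3R,5S) | CC[C@H](O[Si](C)(C)C(C)(C)C)[C@@H]1C[C@@H](C(C)=O)[C@@H](O1)C[C@@H](O[Si](c2ccccc2)(c2ccccc2)C(C)(C)C)[C@@H](OS(C)(=O)=O)CC#CC#C[Si](C)(C)C
F4 | step 10 | oxolan-3-yl acetate (2S,3R,5S) | CC[C@H](O[Si](C)(C)C(C)(C)C)[C@@H]1C[C@@H](OC(C)=O)[C@@H](O1)C[C@@H](O[Si](c2ccccc2)(c2ccccc2)C(C)(C)C)[C@@H](OS(C)(=O)=O)CC#CC#C[Si](C)(C)C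
F5 | step 10 | oxocane 9,13-diol 10-acetate, 7-OTBDPS | C[Si](C)(C)C#CC#CC[C@H]1O[C@H]([C@H](CC)O)C[C@@H](OC(C)=O)[C@H](O)C[C@H]1O[Si](c2ccccc2)(c2ccccc2)C(C)(C)C
F6 | step 11 | oxolan-3-ol (2S,3R,5S) from 16 | CC[C@H](O[Si](C)(C)C(C)(C)C)[C@@H]1C[C@@H](O)[C@@H](O1)C[C@@H](O[Si](c2ccccc2)(c2ccccc2)C(C)(C)C)[C@@H](OS(C)(=O)=O)CC#CC#C[Si](C)(C)C
F7 | step 11 | tert-butyl carbonate of F6 | CC[C@H](O[Si](C)(C)C(C)(C)C)[C@@H]1C[C@@H](OC(=O)OC(C)(C)C)[C@@H](O1)C[C@@H](O[Si](c2ccccc2)(c2ccccc2)C(C)(C)C)[C@@H](OS(C)(=O)=O)CC#CC#C[Si](C)(C)C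
F8 | step 11 | oxocane 9,10-cyclic carbonate, 7-OTBDPS, 13-OTBS | C[Si](C)(C)C#CC#CC[C@H]1O[C@H]([C@H](CC)O[Si](C)(C)C(C)(C)C)C[C@H]2OC(=O)O[C@@H]2C[C@H]1O[Si](c3ccccc3)(c3ccccc3)C(C)(C)C
F9 | step 11 | oxocane 9,10-diol, 7-OTBDPS, 13-OTBS | C[Si](C)(C)C#CC#CC[C@H]1O[C@H]([C@H](CC)O[Si](C)(C)C(C)(C)C)C[C@@H](O)[C@H](O)C[C@H]1O[Si](c2ccccc2)(c2ccccc2)C(C)(C)C
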